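**Retrosynthetic overview**
1. Ring D last: the C8–C15 bond is closed by C-alkylation of the C8 enolate with a C15 allylic chloride; this leaves C16=C17 and fixes C8 from C13.
2. Ring C is not built but released from (+)-nopinone: Lewis-acid cleavage of the cyclobutane bond (C11–C16) unmasks a 4-isopropenylcyclohexanone with C13 already set. C6–C7 comes from radical conjugate addition of a ring A iodide to 3-methylidenenopinone.
3. Lactone: C10–O by hydrogen-atom transfer to C10=C20, oxidation of the C10 radical and capture by the C19 carboxylate. This is the C10 radical/cation that a C9–C10 β-scission of a 9-hydroxykaurane would give, reached without ever making ring B.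
4. Ring A first: epoxide-initiated cation–olefin cyclization (C4–C5 bond) of the Sharpless epoxide of 8-hydroxygeranyl acetate, stopped after one ring; it sets C3, C4 and C5.
5. Order of ring formation: ring A, lactone, ring C (unmasked), ring D.

Assumption: the SMILES is read literally, (3S,4S,5S,8S,10S,13R) in kaurane numbering (used for all locants below), so the C6–C7 chain and the acetoxy group lie on the face of ring A opposite to the lactone bridge.

**Route**

Step 1
Reactants: 1 geranyl acetate
Product: 2 (2E,6E)-8-hydroxygeranyl acetate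
Conditions: SeO2 (0.2 equiv), salicylic acid (0.1 equiv), t-BuOOH (3 equiv), CH2Cl2, 23 °C
Reagents that add atoms: tert-butyl hydroperoxide, CC(C)(C)OO (oxygen passed on through catalytic SeO2, O=[Se]=O)
Why: SeO2-catalysed allylic oxidation (ene reaction followed by [2,3]-sigmatropic shift) attacks the electron-rich terminal trisubstituted alkene at its (E)-methyl group, the alkene next to the acetate being deactivated, and no stereocenter is formed.

Step 2
Reactants: 2 (2E,6E)-8-hydroxygeranyl acetate
Product: 4 silyl ether of the (2S,3S)-epoxy alcohol, via epoxy alcohol 3 (not isolated)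
Conditions: Ti(OiPr)4 (10 mol%), L-(+)-diethyl tartrate (12 mol%), t-BuOOH (2 equiv), 4 Å molecular sieves, CH2Cl2, −20 °C; then imidazole, t-BuMe2SiCl (excess), −20 to 23 °C
Reagents that add atoms: tert-butyl hydroperoxide, CC(C)(C)OO; tert-butyldimethylsilyl chloride, CC(C)(C)[Si](C)(C)Cl
Why: Sharpless asymmetric epoxidation with L-(+)-tartrate delivers oxygen to the face of the (E)-2-methylalk-2-en-1-ol that gives the (2S,3S)-epoxide (the future C3 and C4), the allylic acetate alkene lacking a free hydroxyl is untouched, and the alcohol is silylated in the same flask by standard imidazole-mediated silylation.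

Step 3
Reactants: 4 silyl ether of the (2S,3S)-epoxy alcohol
Product: 6 ring A diacetate with exocyclic C10=C20, via cyclohexanol 5 (not isolated)
Conditions: MeAlCl2 (1.5 equiv), CH2Cl2, −78 °C, 1 h; then pyridine, Ac2O, 4-(dimethylamino)pyridine, −78 to 23 °C
Reagents that add atoms: acetic anhydride, CC(=O)OC(C)=O
Why: Epoxide-initiated cation–olefin (polyene-type) cyclization: MeAlCl2 opens the epoxide at the tertiary carbon while C5 of the (E)-alkene attacks C4 from the back through a chair, so C3–O stays equatorial (3S), C4 is inverted with CH3 axial and CH2OSi equatorial, H5 becomes axial on the face of H3, and the C10 cation loses a C20 proton to the Al–CH3 group to leave the exocyclic alkene (any endocyclic isomer is removed by chromatography); the aluminium alkoxide is then acetylated in the flask.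

Step 4
Reactants: 6 ring A diacetate
Product: 7 ring A primary alcohol (C6–OH)
Conditions: K2CO3 (0.2 equiv), MeOH, 0 °C, stopped at mono-deacetylation
Reagents that add atoms: none
Why: Base-catalysed transesterification (methanolysis) is far faster at the unhindered primary acetate than at the secondary acetate next to the quaternary C4, and no stereocenter is touched.

Step 5
Reactants: 7 ring A primary alcohol
Product: 8 ring A iodide (C6–I)
Conditions: PPh3, imidazole, I2, CH2Cl2, 0 to 23 °C
Reagents that add atoms: iodine, [I][I]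
Why: Appel-type iodination (Garegg–Samuelsson conditions) turns the primary alcohol into the iodide by SN2 displacement of the alkoxyphosphonium group; the hindered silyl ether, the acetate and all stereocenters are unaffected.

Step 6
Reactants: 9 (+)-nopinone
Product: 10 3-methylidenenopinone
Conditions: paraformaldehyde, diisopropylammonium trifluoroacetate (1 equiv), CF3CO2H (10 mol%), THF, reflux
Reagents that add atoms: paraformaldehyde (as formaldehyde), C=O
Why: Direct α-methylenation (Mannich condensation with formaldehyde followed by loss of the amine) can only occur at C3 of nopinone because the other α-carbon is a bridgehead; the bridgehead stereocenters are untouched.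

Step 7
Reactants: 8 ring A iodide; 10 3-methylidenenopinone (3 equiv)
Product: 11 coupled 3-alkylnopinone (C8 epimers)
Conditions: Bu3SnH (1.3 equiv, syringe pump), AIBN (0.2 equiv), PhH, 80 °C
Reagents that add atoms: none
Why: Giese radical conjugate addition: the primary C6 radical from 8 adds to the exocyclic CH2 of the enone (the future C7) faster than it can close onto the neighbouring alkene, the tertiary α-keto radical takes hydrogen from Bu3SnH, and the new C8 center (epimer mixture) is erased again in step 12.

Step 8
Reactants: 11 coupled 3-alkylnopinone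
Product: 12 C19 carboxylic acid
Conditions: CrO3, H2SO4, H2O, acetone, 0 to 23 °C
Reagents that add atoms: water, O
Why: Jones oxidation: the aqueous acid removes the primary silyl ether and hexavalent chromium takes the alcohol through the aldehyde hydrate to the C19 acid, while the secondary acetate, the ketone and the 1,1-disubstituted alkene survive at 0 °C; no stereocenter changes.

Step 9
Reactants: 12 C19 carboxylic acid
Product: 13 19,10-lactone (nopinone still intact)
Conditions: [N,N′-bis(3,5-di-tert-butylsalicylidene)-1,2-cyclohexanediaminato]cobalt (divalent cobalt, 5 mol%), N-fluoro-2,4,6-trimethylpyridinium tetrafluoroborate (1.5 equiv), PhSiH3 (1.5 equiv), PhCF3, 0 to 23 °C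
Reagents that add atoms: none
Why: Cobalt-hydride hydrogen-atom transfer with radical-polar crossover (Mukaiyama-type hydro-acyloxylation under Shigehisa conditions): H is delivered to C20, the tertiary C10 radical is oxidised through its alkylcobalt species to a cation equivalent and is captured irreversibly by the C19 carboxylate, which can reach C10 only from its own face in the ring-flipped chair, so C10 is formed as 10S with C20 equatorial and C5 keeps its configuration (chain anti to the lactone bridge).

Step 10
Reactants: 13 19,10-lactone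
Product: 15 isopropenyl ketone (ring C released from the pinane), via silyl enol ether 14 (not isolated)
Conditions: Me3SiOTf (1.3 equiv), 2,6-di-tert-butyl-4-methylpyridine (2 equiv), CH2Cl2, −78 to −40 °C; then 1 M HCl, THF, 0 °C
Reagents that add atoms: none
Why: Proposed new method: silyl-triflate variant of the known Lewis-acid cyclobutane cleavage of nopinone (done with BF3·OEt2/Ac2O or Me3SiI); O-silylation of the ketone lets the strained C11–C16 bond (about 26 kcal/mol of ring strain) break to a C9=C11 silyl enol ether and a tertiary C16 cation at low temperature where the tert-alkyl lactone is not ionised, the hindered pyridine takes the most accessible methyl proton to give the isopropenyl group, and aqueous acid returns the ketone with C13 unchanged.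

Step 11
Reactants: 15 isopropenyl ketone
Product: 16 allylic chloride
Conditions: Ca(OCl)2, solid CO2, CH2Cl2/H2O, 0 °C
Reagents that add atoms: calcium hypochlorite Ca(OCl)2, [Ca+2].[O-]Cl.[O-]Cl
Why: Ene-type allylic chlorination by HOCl (made from Ca(OCl)2 and CO2, as in carvone to 10-chlorocarvone) puts chlorine on the terminal CH2 and moves the double bond to a methyl group, giving the 2-(chloromethyl)vinyl unit without touching the ketone α-positions or C13.

Step 12
Reactants: 16 allylic chloride
Product: 17 target CNP0204681.1
Conditions: KOt-Bu (1.1 equiv), t-BuOH/THF 1:4, 0 to 23 °C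
Reagents that add atoms: none
Why: Intramolecular enolate C-alkylation (5-exo-tet SN2) under equilibrating conditions: the more substituted C8 enolate displaces the allylic chloride (attack at either end of the 2-substituted allyl unit gives the same product), and since C15 is tied through C16 to C13 it can only bond to C8 on the face of the C13 substituent, which sets C8 as 8S and makes both C8 epimers converge.

**Compound list**

1 | geranyl acetate, (2E)-3,7-dimethylocta-2,6-dien-1-yl acetate | CC(=O)OC/C=C(C)/CCC=C(C)C | starting material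
2 | (2E,6E)-8-hydroxy-3,7-dimethylocta-2,6-dien-1-yl acetate | CC(=O)OC/C=C(C)/CC/C=C(C)/CO | intermediate
3 | (2E)-5-[(2S,3S)-3-(hydroxymethyl)-3-methyloxiran-2-yl]-3-methylpent-2-en-1-yl acetate (formed in the flask) | CC(=O)OC/C=C(C)/CC[C@@H]1O[C@@]1(C)CO | intermediate
4 | (2E)-5-[(2S,3S)-3-({[tert-butyl(dimethyl)silyl]oxy}methyl)-3-methyloxiran-2-yl]-3-methylpent-2-en-1-yl acetate | CC(=O)OC/C=C(C)/CC[C@@H]1O[C@@]1(C)CO[Si](C)(C)C(C)(C)C | intermediate
5 | [(1R,2R,3S)-2-({[tert-butyl(dimethyl)silyl]oxy}methyl)-3-hydroxy-2-methyl-6-methylidenecyclohexyl]methyl acetate (present in the flask as its dichloroaluminium alkoxide) | CC(=O)OC[C@@H]1C(=C)CC[C@H](O)[C@@]1(C)CO[Si](C)(C)C(C)(C)C | intermediate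
6 | (1S,2R,3R)-3-(acetoxymethyl)-2-({[tert-butyl(dimethyl)silyl]oxy}methyl)-2-methyl-4-methylidenecyclohexyl acetate | CC(=O)OC[C@@H]1C(=C)CC[C@H](OC(C)=O)[C@@]1(C)CO[Si](C)(C)C(C)(C)C | intermediate
7 | (1S,2R,3R)-2-({[tert-butyl(dimethyl)silyl]oxy}methyl)-3-(hydroxymethyl)-2-methyl-4-methylidenecyclohexyl acetate | OC[C@@H]1C(=C)CC[C@H](OC(C)=O)[C@@]1(C)CO[Si](C)(C)C(C)(C)C | intermediate
8 | (1S,2R,3R)-2-({[tert-butyl(dimethyl)silyl]oxy}methyl)-3-(iodomethyl)-2-methyl-4-methylidenecyclohexyl acetate | IC[C@@H]1C(=C)CC[C@H](OC(C)=O)[C@@]1(C)CO[Si](C)(C)C(C)(C)C | intermediate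
9 | (+)-nopinone, (1R,5S)-6,6-dimethylbicyclo[3.1.1]heptan-2-one (commercial; ozonolysis product of (−)-β-pinene) | CC1(C)[C@H]2CCC(=O)[C@@H]1C2 | starting material
10 | (1R,5R)-6,6-dimethyl-3-methylidenebicyclo[3.1.1]heptan-2-one (bridgeheads as in 9) | CC1(C)[C@H]2CC(=C)C(=O)[C@@H]1C2 | intermediate
11 | (1R,5S)-3-{2-[(1R,2R,3S)-3-acetoxy-2-({[tert-butyl(dimethyl)silyl]oxy}methyl)-2-methyl-6-methylidenecyclohexyl]ethyl}-6,6-dimethylbicyclo[3.1.1]heptan-2-one, both C8 epimers | CC1(C)[C@H]2CC(CC[C@@H]3C(=C)CC[C@H](OC(C)=O)[C@@]3(C)CO[Si](C)(C)C(C)(C)C)C(=O)[C@@H]1C2 | intermediate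
12 | (1S,2R,6S)-6-acetoxy-2-{2-[(1R,5S)-6,6-dimethyl-2-oxobicyclo[3.1.1]heptan-3-yl]ethyl}-1-methyl-3-methylidenecyclohexane-1-carboxylic acid, both C8 epimers | CC1(C)[C@H]2CC(CC[C@@H]3C(=C)CC[C@H](OC(C)=O)[C@@]3(C)C(=O)O)C(=O)[C@@H]1C2 | intermediate
13 | (1R,5S)-3-{2-[(1S,2S,5S,8S)-2-acetoxy-1,5-dimethyl-7-oxo-6-oxabicyclo[3.2.1]octan-8-yl]ethyl}-6,6-dimethylbicyclo[3.1.1]heptan-2-one, both C8 epimers | CC1(C)[C@H]2CC(CC[C@H]3[C@]4(C)C(=O)O[C@@]3(C)CC[C@@H]4OC(C)=O)C(=O)[C@@H]1C2 | intermediate
14 | trimethylsilyl enol ether (C9=C11) of ketone 15, (13R), formed in the flask | CC(=C)[C@@H]1CC=C(O[Si](C)(C)C)C(CC[C@H]2[C@]3(C)C(=O)O[C@@]2(C)CC[C@@H]3OC(C)=O)C1 | intermediate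
15 | (4R)-2-{2-[(1S,2S,5S,8S)-2-acetoxy-1,5-dimethyl-7-oxo-6-oxabicyclo[3.2.1]octan-8-yl]ethyl}-4-(prop-1-en-2-yl)cyclohexan-1-one, both C8 epimers (ring position 4 is C13) | CC(=C)[C@@H]1CCC(=O)C(CC[C@H]2[C@]3(C)C(=O)O[C@@]2(C)CC[C@@H]3OC(C)=O)C1 | intermediate
16 | (4R)-2-{2-[(1S,2S,5S,8S)-2-acetoxy-1,5-dimethyl-7-oxo-6-oxabicyclo[3.2.1]octan-8-yl]ethyl}-4-(3-chloroprop-1-en-2-yl)cyclohexan-1-one, both C8 epimers | ClCC(=C)[C@@H]1CCC(=O)C(CC[C@H]2[C@]3(C)C(=O)O[C@@]2(C)CC[C@@H]3OC(C)=O)C1 | intermediate
17 | (1S,5R)-1-{2-[(1S,2S,5S,8S)-2-acetoxy-1,5-dimethyl-7-oxo-6-oxabicyclo[3.2.1]octan-8-yl]ethyl}-6-methylidenebicyclo[3.2.1]octan-2-one; kaurane numbering (3S,4S,5S,8S,10S,13R) | C=C1C[C@]2(CC[C@H]3[C@]4(C)C(=O)O[C@@]3(C)CC[C@@H]4OC(C)=O)C[C@H]1CCC2=O | target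

**Step count and weak points**

Total step count: 12. Longest linear sequence: 11 steps (steps 1–5 and 7–12 from geranyl acetate); step 6 is a one-step side branch.

The three steps most likely to fail are 9, 10 and 12.

Step 9 is the riskiest. The carboxylate can reach C10 only in the ring-flipped chair, where the acetoxy group and the C6 chain are both axial. Cobalt-hydride isomerisation of the alkene (in the worst case to the tetrasubstituted C5=C10 olefin, which would scramble C5) or capture by fluoride may therefore win. The fallback sets out from acid 12 and closes the lactone by a kinetic iodolactonisation (I2, NaHCO3, MeCN, 0 °C, dark) to the 20-iodo lactone F1. Its primary iodide is then removed with Bu3SnH and AIBN (PhH, 80 °C), which comes back to the route at 13. The iodonium pathway never passes through a free C10 cation, so C5 cannot epimerise.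

Step 10 has two weak points. The strained tertiary lactone may ionise under Me3SiOTf the way a tert-alkyl ester does, and proton loss from the C16 cation may give the isopropylidene isomer, which destroys C13. The fallback cleaves the cyclobutane before the lactone exists. It sets out from 11: Me3SiOTf and 2,6-di-tert-butyl-4-methylpyridine (or BF3·OEt2, which is now tolerable) give the trimethylsilyl enol ether F2, which 1 M HCl in THF hydrolyses to the isopropenyl ketone F3; alkene isomers can be separated here. CrO3/H2SO4 then gives the isopropenyl keto acid F4. Two 1,1-disubstituted alkenes are now present, so the lactone is closed by iodolactonisation (I2, NaHCO3, MeCN), which only the C10=C20 alkene with its internal carboxylate can undergo, to the isopropenyl iodolactone F5. Bu3SnH and AIBN remove the iodine and the route is rejoined at 15.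

Step 12 depends on enolate regiochemistry. The C11 enolate can reach C15 as easily as the C8 enolate, and only the preference for the more substituted enolate under equilibrating conditions favours the wanted bond. The fallback blocks C11. It sets out from the silyl enol ether 14 (isolated instead of hydrolysed): Pd(OAc)2 (1.1 equiv, MeCN, 23 °C, Saegusa–Ito oxidation) gives the C11=C12 enone F6. Ene chlorination as in step 11 (the enone alkene is electron-poor and inert) gives the chloro enone F7. LiN(SiMe3)2 (THF, −78 to 0 °C) can now deprotonate only C8 on the α side, and the alkylation gives the bicyclic enone F8. Conjugate reduction with [(Ph3P)CuH]6 (PhH, 23 °C) leaves the exocyclic alkene alone and comes back to the route at the target 17.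

**Further compounds**

F1 | step 9 | 20-iodo lactone (13 with CH2I in place of the C20 methyl) | CC1(C)[C@H]2CC(CC[C@H]3[C@]4(C)C(=O)O[C@@]3(CI)CC[C@@H]4OC(C)=O)C(=O)[C@@H]1C2
F2 | step 10 | trimethylsilyl enol ether (C9=C11) of the ring-opened ketone from 11 | CC(=C)[C@@H]1CC=C(O[Si](C)(C)C)C(CC[C@@H]2C(=C)CC[C@H](OC(C)=O)[C@@]2(C)CO[Si](C)(C)C(C)(C)C)C1
F3 | step 10 | isopropenyl ketone carrying the ring A silyl ether and C10=C20 | CC(=C)[C@@H]1CCC(=O)C(CC[C@@H]2C(=C)CC[C@H](OC(C)=O)[C@@]2(C)CO[Si](C)(C)C(C)(C)C)C1
F4 | step 10 | isopropenyl keto acid (C19 acid) | CC(=C)[C@@H]1CCC(=O)C(CC[C@@H]2C(=C)CC[C@H](OC(C)=O)[C@@]2(C)C(=O)O)C1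
F5 | step 10 | isopropenyl iodolactone (15 with CH2I in place of the C20 methyl) | CC(=C)[C@@H]1CCC(=O)C(CC[C@H]2[C@]3(C)C(=O)O[C@@]2(CI)CC[C@@H]3OC(C)=O)C1
F6 | step 12 | C11=C12 enone of 15 | CC(=C)[C@@H]1C=CC(=O)C(CC[C@H]2[C@]3(C)C(=O)O[C@@]2(C)CC[C@@H]3OC(C)=O)C1
F7 | step 12 | chloro enone (allylic chloride of F6) | ClCC(=C)[C@@H]1C=CC(=O)C(CC[C@H]2[C@]3(C)C(=O)O[C@@]2(C)CC[C@@H]3OC(C)=O)C1
F8 | step 12 | bicyclic enone (11,12-didehydro target) | C=C1C[C@]2(CC[C@H]3[C@]4(C)C(=O)O[C@@]3(C)CC[C@@H]4OC(C)=O)C[C@H]1C=CC2=O
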